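**Retrosynthetic overview**
1. Rings A, B and C and both stereocentres (2R,3R) are bought together in (+)-taxifolin 1; no ring is formed in the route.
2. C5–O to C5–H: mask the 7-, 3'- and 4'-OH with benzyl bromide 2 (gives 3), convert the chelated 5-OH into a triflate with PhNTf2 4 (gives 5), and reduce it (gives 6).
3. Unmask by hydrogenolysis to (2R,3R)-fustin 7; this must come before the geranyl ether, whose alkenes would not survive H2.
4. Last disconnection, O7–C1'': regioselective O-alkylation of the most acidic phenol of 7 with geranyl bromide 8 gives the target 9.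

Assumption: commercial (+)-taxifolin is the (2R,3R) enantiomer of high optical purity and is used as bought.

**Step 1**
Reactants: 1 (+)-taxifolin; 2 benzyl bromide
Product: 3 7,3',4'-tri-O-benzyltaxifolin, (2R,3R)-7-(benzyloxy)-2-[3,4-bis(benzyloxy)phenyl]-3,5-dihydroxy-2,3-dihydro-4H-chromen-4-one
Conditions: BnBr (3.3 equiv), K2CO3 (3.5 equiv), DMF, rt, N2, 16 h
Reagents that add atoms: benzyl bromide, BrCc1ccccc1
Why: Williamson ether synthesis (SN2) in which K2CO3 ionises only the three non-chelated phenols (7-OH and the catechol), while the 5-OH, hydrogen-bonded to the C4 carbonyl, and the aliphatic 3-OH stay free and the two bought stereocentres are not touched.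

**Step 2**
Reactants: 3 7,3',4'-tri-O-benzyltaxifolin; 4 N-phenyl-bis(trifluoromethanesulfonimide) (PhNTf2)
Product: 5 (2R,3R)-7-(benzyloxy)-2-[3,4-bis(benzyloxy)phenyl]-3-hydroxy-4-oxo-3,4-dihydro-2H-chromen-5-yl trifluoromethanesulfonate
Conditions: PhNTf2 (1.3 equiv), Et3N (2.5 equiv), DMAP (0.2 equiv), CH2Cl2, 0 °C to rt
Reagents that add atoms: N-phenyl-bis(trifluoromethanesulfonimide), O=S(=O)(N(c1ccccc1)S(=O)(=O)C(F)(F)F)C(F)(F)F
Why: Chemoselective phenol O-triflation, because the mild triflyl donor PhNTf2 reacts with the phenoxide of the only remaining phenol (5-OH) but not with the secondary 3-OH under amine base, so no stereocentre is affected.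

**Step 3**
Reactants: 5 the 5-O-triflate
Product: 6 7,3',4'-tri-O-benzylfustin, (2R,3R)-7-(benzyloxy)-2-[3,4-bis(benzyloxy)phenyl]-3-hydroxy-2,3-dihydro-4H-chromen-4-one
Conditions: Pd(OAc)2 (5 mol%), dppp (6 mol%), HCO2H (3 equiv), Et3N (4 equiv), DMF, 65 °C
Reagents that add atoms: none
Why: Palladium-catalysed formate transfer hydrogenolysis of an aryl triflate, in which zerovalent palladium inserts into the C5–OTf bond next to the carbonyl, formate delivers hydride with loss of CO2 and reductive elimination forms C5–H, leaving benzyl ethers, ketone and both stereocentres intact.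

**Step 4**
Reactants: 6 7,3',4'-tri-O-benzylfustin
Product: 7 (2R,3R)-fustin, (2R,3R)-2-(3,4-dihydroxyphenyl)-3,7-dihydroxy-2,3-dihydro-4H-chromen-4-one
Conditions: H2 (1 atm), 10% Pd/C, EtOAc/MeOH 1:1, rt
Reagents that add atoms: none
Why: Neutral heterogeneous catalytic hydrogenolysis cleaves the three aryl benzyl ethers much faster than it reduces the aryl ketone or the C2–O1 bond, so the phenols are freed without touching C2 or C3.

**Step 5**
Reactants: 7 (2R,3R)-fustin; 8 geranyl bromide, (2E)-1-bromo-3,7-dimethylocta-2,6-diene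
Product: 9 target, (2R,3R)-2-(3,4-dihydroxyphenyl)-7-{[(2E)-3,7-dimethylocta-2,6-dien-1-yl]oxy}-3-hydroxy-2,3-dihydro-4H-chromen-4-one (7-O-geranylfustin)
Conditions: geranyl bromide (1.05 equiv), K2CO3 (1.1 equiv), acetone, rt, argon, dark
Reagents that add atoms: geranyl bromide, CC(C)=CCC/C(C)=C/CBr
Why: Regioselective Williamson etherification (SN2 at the primary allylic bromide, E-alkene bought in 8), since one equivalent of weak base ionises mainly the 7-OH, the most acidic phenol because it is para to the C4 carbonyl, so geranyl goes on O7 and C2/C3 stay unchanged.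

**Compound list**
1 | (+)-taxifolin, (2R,3R)-2-(3,4-dihydroxyphenyl)-3,5,7-trihydroxy-2,3-dihydro-4H-chromen-4-one | Oc1cc(O)c2c(c1)O[C@H](c1ccc(O)c(O)c1)[C@@H](O)C2=O | starting material
2 | benzyl bromide | BrCc1ccccc1 | starting material
3 | 7,3',4'-tri-O-benzyltaxifolin | c1ccccc1COc1cc(O)c2c(c1)O[C@H](c1ccc(OCc3ccccc3)c(OCc3ccccc3)c1)[C@@H](O)C2=O | intermediate
4 | N-phenyl-bis(trifluoromethanesulfonimide) | O=S(=O)(N(c1ccccc1)S(=O)(=O)C(F)(F)F)C(F)(F)F | starting material
5 | 7,3',4'-tri-O-benzyltaxifolin 5-O-triflate | c1ccccc1COc1cc(OS(=O)(=O)C(F)(F)F)c2c(c1)O[C@H](c1ccc(OCc3ccccc3)c(OCc3ccccc3)c1)[C@@H](O)C2=O | intermediate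
6 | 7,3',4'-tri-O-benzylfustin | c1ccccc1COc1ccc2c(c1)O[C@H](c1ccc(OCc3ccccc3)c(OCc3ccccc3)c1)[C@@H](O)C2=O | intermediate
7 | (2R,3R)-fustin | Oc1ccc2c(c1)O[C@H](c1ccc(O)c(O)c1)[C@@H](O)C2=O | intermediate
8 | geranyl bromide | CC(C)=CCC/C(C)=C/CBr | starting material
9 | 7-O-geranyl-(2R,3R)-fustin (CNP0508026.1) | CC(C)=CCC/C(C)=C/COc1ccc2c(c1)O[C@H](c1ccc(O)c(O)c1)[C@@H](O)C2=O | target

**Totals**
Total step count: 5. Longest linear sequence: 5 steps (1 to 9).

**Three steps most likely to fail**

Step 1 (tri-O-benzylation). The carbonate base can epimerise C2 by reversible ring opening, over-alkylate the 5-OH, or C-benzylate ring A. The trans isomer is thermodynamically preferred, which limits but does not remove the risk. The fallback sets out from 1 and uses acid-labile acetals under amine base only. MOMCl (3.3 equiv), iPr2NEt, CH2Cl2, 0 °C gives 7,3',4'-tris-O-(methoxymethyl)taxifolin F1. PhNTf2, Et3N, DMAP then gives 7,3',4'-tris-O-(methoxymethyl)taxifolin 5-O-triflate F2. Pd(OAc)2, dppp, HCO2H, Et3N in DMF at 65 °C gives 7,3',4'-tris-O-(methoxymethyl)fustin F3. HCl in MeOH at 40 °C removes the acetals, and the route is rejoined at 7.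

Step 3 (triflate reduction). The hindered, electron-rich triflate may be hydrolysed back to the phenol, or the warm amine may erode C2/C3. The fallback sets out from 3 and avoids both the triflate and homogeneous palladium. 5-Chloro-1-phenyl-1H-tetrazole, K2CO3, DMF, 50 °C gives 7,3',4'-tri-O-benzyltaxifolin 5-O-(1-phenyl-1H-tetrazol-5-yl) ether F4. H2, 10% Pd/C, EtOH/EtOAc, 40 °C then cleaves the activated aryl C5–O bond (Musliner–Gates hydrogenolysis) and the three benzyl ethers in one operation. The route is rejoined at 7; compounds 5 and 6 are bypassed.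

Step 5 (7-O-geranylation). Competing alkylation at 4'-OH or 3'-OH, bis-alkylation, and base or air damage to the free catechol are all possible. The fallback sets out from 7 and masks the catechol under base-free conditions. PhB(OH)2, MgSO4, THF, rt gives fustin 3',4'-O-phenylboronate F5. Mitsunobu etherification of the only free phenol with geraniol, PPh3 and DIAD in THF (0 °C to rt) gives 7-O-geranylfustin 3',4'-O-phenylboronate F6. Hydrolysis of the boronate in THF/H2O on work-up rejoins the route at 9.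

**Further compounds**
F1 | step 1 | 7,3',4'-tris-O-(methoxymethyl)taxifolin | COCOc1cc(O)c2c(c1)O[C@H](c1ccc(OCOC)c(OCOC)c1)[C@@H](O)C2=O
F2 | step 1 | 7,3',4'-tris-O-(methoxymethyl)taxifolin 5-O-triflate | COCOc1cc(OS(=O)(=O)C(F)(F)F)c2c(c1)O[C@H](c1ccc(OCOC)c(OCOC)c1)[C@@H](O)C2=O
F3 | step 1 | 7,3',4'-tris-O-(methoxymethyl)fustin | COCOc1ccc2c(c1)O[C@H](c1ccc(OCOC)c(OCOC)c1)[C@@H](O)C2=O
F4 | step 3 | 7,3',4'-tri-O-benzyltaxifolin 5-O-(1-phenyl-1H-tetrazol-5-yl) ether | c1ccccc1COc1cc(Oc3nnnn3-c3ccccc3)c2c(c1)O[C@H](c1ccc(OCc3ccccc3)c(OCc3ccccc3)c1)[C@@H](O)C2=O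
F5 | step 5 | fustin 3',4'-O-phenylboronate | Oc1ccc2c(c1)O[C@H](c1ccc3OB(c4ccccc4)Oc3c1)[C@@H](O)C2=O
F6 | step 5 | 7-O-geranylfustin 3',4'-O-phenylboronate | CC(C)=CCC/C(C)=C/COc1ccc2c(c1)O[C@H](c1ccc3OB(c4ccccc4)Oc3c1)[C@@H](O)C2=O
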